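**Retrosynthetic overview**
1. Rings A and B with the C5/C10 stereocentres, C11–C13 and C24 are taken intact from (−)-sclareol 1 → Δ8 methyl ketone 5 → 2-triflyloxy-1-alkene 7; no carbocycle is built or broken.
2. The butenolide ring is bought as 4-bromofuran-2(5H)-one 8 and extended with propargyl alcohol 9 (C14–C16) to ynal 11.
3. C13–C14 disconnection: Nozaki–Hiyama–Kishi union of 7 and 11 → enynol 13; the (15Z) olefin comes from semihydrogenation → bis-allylic alcohol 14.
4. Key disconnection (last step): the C24–O bond of target 17, made by suprafacial 1,3-transposition of the C14 hydroxyl of 14, which also sets the (13E) olefin.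
5. Ring order: none formed — the decalin comes from the chiral pool, the lactone ring from 8.

Locants: labdane numbering for C1–C13; C14–C16 are the diene carbons, C17–C19 and C25 the butenolide, C24 the CH2OH carbon. Dec = (4aS,8aS)-2,5,5,8a-tetramethyl-3,4,4a,5,6,7,8,8a-octahydronaphthalen-1-yl (trans-decalin, 10β-CH3, 5α-H, Δ8 olefin).

Assumption: the target SMILES decodes to the natural (5S,10S) configuration of (−)-sclareol with (13E,15Z) olefins, and 4-bromofuran-2(5H)-one is taken as a catalogue compound.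

**Step 1**
Reactants: 1 (−)-sclareol
Product: 3 hydroxy ketone 4-[(1R,2R,4aS,8aS)-2-hydroxy-2,5,5,8a-tetramethyldecahydronaphthalen-1-yl]butan-2-one, via α-hydroxy aldehyde 2 (not isolated)
Conditions: OsO4 (1 mol%), NaIO4 (4 equiv), t-BuOH/H2O, 45 °C
Reagents that add atoms: none
Why: Lemieux–Johnson oxidative cleavage — the only olefin (the vinyl group) is dihydroxylated and cleaved, and periodate then cleaves the tertiary α-hydroxy aldehyde 2 to the methyl ketone (its oxygen is the old C13 hydroxyl oxygen), leaving C5, C8, C9 and C10 untouched.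

**Step 2**
Reactants: 3 hydroxy ketone
Product: 5 Δ8 methyl ketone 4-Dec-butan-2-one, via sclareol oxide 4 (not isolated)
Conditions: aq. HI (57%, 10 mol%), toluene, 85 °C
Reagents that add atoms: none
Why: Acid-catalysed E1 dehydration under thermodynamic (Zaitsev) control — cyclodehydration to enol ether 4 is reversible, and re-ionisation at tertiary C8 with proton loss from C9 funnels material to the tetrasubstituted Δ8 keto-olefin, which removes the C8/C9 stereocentres while C5 and C10 cannot ionise and keep the sclareol configuration.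

**Step 3**
Reactants: 5 Δ8 methyl ketone
Product: 7 enol triflate 4-Dec-but-1-en-2-yl trifluoromethanesulfonate, via potassium enolate 6 (not isolated)
Conditions: KN(SiMe3)2, THF, −78 °C; PhNTf2, −78 → 0 °C
Reagents that add atoms: N-phenylbis(trifluoromethanesulfonimide), PhNTf2, O=S(=O)(N(c1ccccc1)S(=O)(=O)C(F)(F)F)C(F)(F)F
Why: Kinetic enolate formation and O-triflation — the bulky amide removes a proton from the unhindered methyl group at −78 °C and PhNTf2 traps the terminal enolate on oxygen, with no stereocentre involved.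

**Step 4**
Reactants: 8 4-bromofuran-2(5H)-one; 9 prop-2-yn-1-ol
Product: 10 4-(3-hydroxyprop-1-yn-1-yl)furan-2(5H)-one
Conditions: PdCl2(PPh3)2 (3 mol%), CuI (5 mol%), i-Pr2NEt, THF, rt
Reagents that add atoms: none
Why: Sonogashira coupling — the β-bromo enoate carbon of 8 adds readily to zerovalent palladium and couples with the copper-activated terminal alkyne 9, and a tertiary amine base cannot add–eliminate at the vinylogous acyl bromide.

**Step 5**
Reactants: 10 propargylic alcohol
Product: 11 ynal 3-(5-oxo-2,5-dihydrofuran-3-yl)prop-2-ynal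
Conditions: Dess–Martin periodinane, CH2Cl2, 0 °C (used at once in step 6)
Reagents that add atoms: none
Why: Dess–Martin oxidation of a primary propargylic alcohol stops at the ynal under neutral, non-nucleophilic conditions that spare the butenolide.

**Step 6**
Reactants: 7 enol triflate (1.3 equiv); 11 ynal
Product: 13 enynol 4-[(3RS)-3-hydroxy-4-methylidene-6-Dec-hex-1-yn-1-yl]furan-2(5H)-one, via chromium alkoxide 12 (not isolated)
Conditions: CrCl2 (4 equiv), NiCl2 (2 mol%), DMF, rt; aqueous work-up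
Reagents that add atoms: none
Why: Nozaki–Hiyama–Kishi coupling — nickel-catalysed activation of the alkenyl triflate and transfer to chromium gives a carbon nucleophile that adds only to the aldehyde (not to the lactone, alkyne or olefins) to give alkoxide 12; the new carbinol centre forms as a 1:1 epimer mixture, which does not matter because step 8 erases it.

**Step 7**
Reactants: 13 enynol
Product: 14 bis-allylic alcohol 4-[(1Z,3RS)-3-hydroxy-4-methylidene-6-Dec-hex-1-en-1-yl]furan-2(5H)-one
Conditions: H2 (1 atm), Pd/CaCO3 poisoned with Pb(OAc)2 (5 mol% Pd), quinoline, EtOAc, rt, stopped at 1 equiv H2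
Reagents that add atoms: none
Why: Lindlar-type semihydrogenation — syn delivery of H2 on lead-poisoned palladium turns the alkyne into the (Z)-olefin and leaves the 1,1-disubstituted, tetrasubstituted and lactone olefins alone.

**Step 8**
Reactants: 14 bis-allylic alcohol
Product: 17 target 4-[(1Z,3E)-4-(hydroxymethyl)-6-Dec-hexa-1,3-dien-1-yl]furan-2(5H)-one, via secondary perrhenate ester 15 (not isolated), via primary perrhenate ester 16 (not isolated)
Conditions: Ph3SiOReO3 (5 mol%), 2,6-di-tert-butyl-4-methylpyridine (10 mol%), Et2O, −50 → −20 °C, dark; pH 7 buffer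
Reagents that add atoms: none
Why: Proposed new method: oxo-rhenium-catalysed suprafacial 1,3-hydroxyl transposition on a cross-conjugated, acceptor-substituted (Z)-penta-1,4-dien-3-ol, a substrate class on which arm-selective transposition with retention of a Z-olefin has not been shown. Alcohol 14 exchanges onto heptavalent rhenium to give allyl perrhenate 15, whose chair-like [3,3] shift bonds one Re=O oxygen to C24 as the C14–O bond breaks. The new C24–O oxygen is therefore a former oxo ligand, and the old carbinol oxygen stays on rhenium. The (Z)-alkenyl group sits equatorial in the chair and so ends cis to C12 in the new C13=C14 bond (13E); both C14 epimers converge. The shift should run only through the CH2= arm, whose terminus is unhindered, because the other terminus (C16) is Z-substituted (axial in the chair) and bound to the electron-poor butenolide, so the Z-olefin is never converted to a single bond. Alcoholysis of 16 by 14 turns the catalyst over, and the gain of a fully conjugated trienolide with a trisubstituted olefin makes the step downhill. The hindered pyridine keeps the medium free of perrhenic acid, so neither the Δ8 olefin nor an allyl cation is engaged. Closest known reaction type: Ph3SiOReO3- or Re2O7-catalysed 1,3-isomerisation of simple allylic alcohols, the oxo-metal counterpart of a Claisen-type [3,3] shift.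

**Compound list**
1 | (−)-sclareol, (1R,2R,4aS,8aS)-1-[(3R)-3-hydroxy-3-methylpent-4-en-1-yl]-2,5,5,8a-tetramethyldecahydronaphthalen-2-ol | C[C@]1(O)[C@H](CC[C@@](C)(O)C=C)[C@@]2(C)CCCC(C)(C)[C@@H]2CC1 | starting material
2 | (2R)-2-hydroxy-4-[(1R,2R,4aS,8aS)-2-hydroxy-2,5,5,8a-tetramethyldecahydronaphthalen-1-yl]-2-methylbutanal | C[C@]1(O)[C@H](CC[C@@](C)(O)C=O)[C@@]2(C)CCCC(C)(C)[C@@H]2CC1 | intermediate
3 | 4-[(1R,2R,4aS,8aS)-2-hydroxy-2,5,5,8a-tetramethyldecahydronaphthalen-1-yl]butan-2-one | C[C@]1(O)[C@H](CCC(C)=O)[C@@]2(C)CCCC(C)(C)[C@@H]2CC1 | intermediate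
4 | sclareol oxide, (4aR,6aS,10aS,10bR)-3,4a,7,7,10a-pentamethyl-4a,5,6,6a,7,8,9,10,10a,10b-decahydro-1H-benzo[f]chromene | C[C@]1(OC(C)=CC3)[C@H]3[C@@]2(C)CCCC(C)(C)[C@@H]2CC1 | intermediate
5 | 4-[(4aS,8aS)-2,5,5,8a-tetramethyl-3,4,4a,5,6,7,8,8a-octahydronaphthalen-1-yl]butan-2-one | CC1=C(CCC(C)=O)[C@@]2(C)CCCC(C)(C)[C@@H]2CC1 | intermediate
6 | potassium 4-[(4aS,8aS)-2,5,5,8a-tetramethyl-3,4,4a,5,6,7,8,8a-octahydronaphthalen-1-yl]but-1-en-2-olate | CC1=C(CCC(=C)[O-])[C@@]2(C)CCCC(C)(C)[C@@H]2CC1.[K+] | intermediate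
7 | 4-[(4aS,8aS)-2,5,5,8a-tetramethyl-3,4,4a,5,6,7,8,8a-octahydronaphthalen-1-yl]but-1-en-2-yl trifluoromethanesulfonate | CC1=C(CCC(=C)OS(=O)(=O)C(F)(F)F)[C@@]2(C)CCCC(C)(C)[C@@H]2CC1 | intermediate
8 | 4-bromofuran-2(5H)-one | BrC1=CC(=O)OC1 | starting material
9 | prop-2-yn-1-ol | OCC#C | starting material
10 | 4-(3-hydroxyprop-1-yn-1-yl)furan-2(5H)-one | OCC#CC1=CC(=O)OC1 | intermediate
11 | 3-(5-oxo-2,5-dihydrofuran-3-yl)prop-2-ynal | O=CC#CC1=CC(=O)OC1 | intermediate
12 | dichlorochromium alkoxide of 13 (CrCl2 on the carbinol oxygen; C3 epimers) | CC1=C(CCC(=C)C(O[Cr](Cl)Cl)C#CC2=CC(=O)OC2)[C@@]2(C)CCCC(C)(C)[C@@H]2CC1 | intermediate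
13 | 4-[(3RS)-3-hydroxy-4-methylidene-6-[(4aS,8aS)-2,5,5,8a-tetramethyl-3,4,4a,5,6,7,8,8a-octahydronaphthalen-1-yl]hex-1-yn-1-yl]furan-2(5H)-one | CC1=C(CCC(=C)C(O)C#CC2=CC(=O)OC2)[C@@]2(C)CCCC(C)(C)[C@@H]2CC1 | intermediate
14 | 4-[(1Z,3RS)-3-hydroxy-4-methylidene-6-[(4aS,8aS)-2,5,5,8a-tetramethyl-3,4,4a,5,6,7,8,8a-octahydronaphthalen-1-yl]hex-1-en-1-yl]furan-2(5H)-one | CC1=C(CCC(=C)C(O)/C=C\C2=CC(=O)OC2)[C@@]2(C)CCCC(C)(C)[C@@H]2CC1 | intermediate
15 | trioxorhenium (perrhenate) ester of 14 at the secondary C3 oxygen | CC1=C(CCC(=C)C(O[Re](=O)(=O)=O)/C=C\C2=CC(=O)OC2)[C@@]2(C)CCCC(C)(C)[C@@H]2CC1 | intermediate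
16 | trioxorhenium (perrhenate) ester of 17 at the primary oxygen, (1Z,3E) | CC1=C(CC/C(=C\C=C/C2=CC(=O)OC2)CO[Re](=O)(=O)=O)[C@@]2(C)CCCC(C)(C)[C@@H]2CC1 | intermediate
17 | 4-[(1Z,3E)-4-(hydroxymethyl)-6-[(4aS,8aS)-2,5,5,8a-tetramethyl-3,4,4a,5,6,7,8,8a-octahydronaphthalen-1-yl]hexa-1,3-dien-1-yl]furan-2(5H)-one | CC1=C(CC/C(=C\C=C/C2=CC(=O)OC2)CO)[C@@]2(C)CCCC(C)(C)[C@@H]2CC1 | target

**Totals**
Total steps: 8. Longest linear sequence: 6 (steps 1, 2, 3, 6, 7, 8). No protecting groups are used.

**Three steps most likely to fail**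

Step 8 (proposed new step). Risks are Z→E erosion at C15=C16, a shift through the wrong arm, or acid-triggered cyclisation onto the Δ8 olefin. The fallback uses known chemistry and moves the C–O transposition to the alkyne stage, done stepwise. It sets out from 13. SOCl2 in Et2O at 0 °C gives, by the classical cyclic (SNi′) allylic rearrangement, the rearranged primary allylic chloride F1. HCO2Na with catalytic Bu4NI in DMF displaces chloride to give the allylic formate F2. Brief aq. NaHCO3/MeOH at 0 °C frees the (E)-enynol F3. Cis-semireduction of the conjugated alkyne with Zn activated with Cu(OAc)2 and AgNO3 in MeOH/H2O then gives 17, where the fallback comes back to the route.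

Step 7. Risks are over-reduction of the conjugated lactone diene or Z/E leakage on the catalyst. The fallback installs the Z-olefin by cross-coupling with retention instead of hydrogenation. It sets out from 9 and also uses 7 and 8. LiAlH4 in THF followed by Bu3SnOTf (trans-hydroalumination, then tin for aluminium) gives the (Z)-stannyl allylic alcohol F4. MnO2 in CH2Cl2 gives the (Z)-stannyl enal F5. CrCl2/NiCl2 coupling with 7 gives the (Z)-stannyl dienol F6. Stille coupling of F6 with 8 (Pd(PPh3)4, CuI, DMF, rt) gives 14, where the fallback comes back to the route.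

Step 6. Risks are decomposition of ynal 11 or its reduction by divalent chromium. The fallback attaches the lactone after the fragment union. It sets out from 7. CrCl2/NiCl2 coupling with commercial 3-(trimethylsilyl)prop-2-ynal gives the silyl enynol F7. K2CO3/MeOH gives the terminal alkyne F8. Sonogashira coupling of F8 with 8 (PdCl2(PPh3)2, CuI, i-Pr2NEt, THF) gives 13, where the fallback comes back to the route.

**Further compounds**
F1 | step 8 | 4-[(3E)-4-(chloromethyl)-6-[(4aS,8aS)-2,5,5,8a-tetramethyl-3,4,4a,5,6,7,8,8a-octahydronaphthalen-1-yl]hex-3-en-1-yn-1-yl]furan-2(5H)-one | CC1=C(CC/C(=C\C#CC2=CC(=O)OC2)CCl)[C@@]2(C)CCCC(C)(C)[C@@H]2CC1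
F2 | step 8 | 4-[(3E)-4-(formyloxymethyl)-6-[(4aS,8aS)-2,5,5,8a-tetramethyl-3,4,4a,5,6,7,8,8a-octahydronaphthalen-1-yl]hex-3-en-1-yn-1-yl]furan-2(5H)-one | CC1=C(CC/C(=C\C#CC2=CC(=O)OC2)COC=O)[C@@]2(C)CCCC(C)(C)[C@@H]2CC1
F3 | step 8 | 4-[(3E)-4-(hydroxymethyl)-6-[(4aS,8aS)-2,5,5,8a-tetramethyl-3,4,4a,5,6,7,8,8a-octahydronaphthalen-1-yl]hex-3-en-1-yn-1-yl]furan-2(5H)-one | CC1=C(CC/C(=C\C#CC2=CC(=O)OC2)CO)[C@@]2(C)CCCC(C)(C)[C@@H]2CC1
F4 | step 7 | (2Z)-3-(tributylstannyl)prop-2-en-1-ol | CCCC[Sn](CCCC)(CCCC)/C=C\CO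
F5 | step 7 | (2Z)-3-(tributylstannyl)prop-2-enal | CCCC[Sn](CCCC)(CCCC)/C=C\C=O
F6 | step 7 | (1Z,3RS)-4-methylidene-6-[(4aS,8aS)-2,5,5,8a-tetramethyl-3,4,4a,5,6,7,8,8a-octahydronaphthalen-1-yl]-1-(tributylstannyl)hex-1-en-3-ol | CC1=C(CCC(=C)C(O)/C=C\[Sn](CCCC)(CCCC)CCCC)[C@@]2(C)CCCC(C)(C)[C@@H]2CC1
F7 | step 6 | (3RS)-4-methylidene-6-[(4aS,8aS)-2,5,5,8a-tetramethyl-3,4,4a,5,6,7,8,8a-octahydronaphthalen-1-yl]-1-(trimethylsilyl)hex-1-yn-3-ol | CC1=C(CCC(=C)C(O)C#C[Si](C)(C)C)[C@@]2(C)CCCC(C)(C)[C@@H]2CC1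
F8 | step 6 | (3RS)-4-methylidene-6-[(4aS,8aS)-2,5,5,8a-tetramethyl-3,4,4a,5,6,7,8,8a-octahydronaphthalen-1-yl]hex-1-yn-3-ol | CC1=C(CCC(=C)C(O)C#C)[C@@]2(C)CCCC(C)(C)[C@@H]2CC1
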